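**Plan**

- The retrosynthesis first cuts the ketone bond C(=O)–C1' to ring A (acyl substitution on an N-methoxy-N-methylamide by lithiated tris-MOM phloroglucinol). It then cuts the two aryl–CH2 bonds C3–C1'' and C5–C1'' of ring B (both prenyl groups leave as prenylzinc bromide), and last the two C–Br bonds, back to a para-substituted phenol.
- Enabling feature: C3 and C5 of ring B are exactly the two carbons ortho to O4, and the para carbon C1 carries the three-carbon chain. Bromination of the free phenol can therefore mark only these two carbons for cross-coupling.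
- Forward: methyl 3-(4-hydroxyphenyl)propanoate is dibrominated and MOM-protected, both prenyl groups are attached in one twofold Negishi coupling, the ester becomes the Weinreb amide, ring A is joined as its aryllithium, and the four MOM ethers are removed.
- Both rings are bought and no ring is formed. The target has no stereocentre and no stereogenic alkene, so the only selectivity to secure is linear (CH2-bound) against branched (CMe2-bound) prenyl attachment, which the Pd/CPhos catalyst supplies.

Key step: step 4

Remark: in steps 1, 4, 6 and 8 one reagent acts at two to four like positions in a single operation; each is counted as one reaction and the partly converted species are not numbered.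

**Step 1**
Reactants: 1 methyl 3-(4-hydroxyphenyl)propanoate
Product: 2 methyl 3-(3,5-dibromo-4-hydroxyphenyl)propanoate
Conditions: Br2 (2.1 equiv), AcOH, rt
Reagents that add atoms: bromine, BrBr
Why: Electrophilic aromatic bromination is directed by the hydroxyl group to its two ortho carbons because the para carbon is blocked by the side chain, so the reaction should stop cleanly at the 3,5-dibromide.

**Step 2**
Reactants: 2 methyl 3-(3,5-dibromo-4-hydroxyphenyl)propanoate
Product: 3 methyl 3-[3,5-dibromo-4-(methoxymethoxy)phenyl]propanoate
Conditions: MOMCl, i-Pr2NEt, CH2Cl2, 0 °C to rt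
Reagents that add atoms: chloromethyl methyl ether, COCCl
Why: O-alkylation of the acidic 2,6-dibromophenol with the small, very reactive α-chloro ether (MOM protection) should proceed despite the two flanking bromines and removes the proton that would otherwise destroy the zinc reagent.

**Step 3**
Reactants: 4 prenyl bromide (1-bromo-3-methylbut-2-ene)
Product: 5 prenylzinc bromide, kept as a titrated THF solution
Conditions: Zn dust (activated with BrCH2CH2Br, Me3SiCl), LiCl, THF, 0 °C, slow addition
Reagents that add atoms: zinc, [Zn]
Why: Direct oxidative insertion of zinc into the allylic C–Br bond is fast at 0 °C, and LiCl together with slow addition should keep Wurtz homocoupling low.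

**Step 4**
Reactants: 3 methyl 3-[3,5-dibromo-4-(methoxymethoxy)phenyl]propanoate; 5 prenylzinc bromide (3 equiv)
Product: 6 methyl 3-[4-(methoxymethoxy)-3,5-bis(3-methylbut-2-en-1-yl)phenyl]propanoate
Conditions: Pd(OAc)2 (4 mol %), CPhos (8 mol %), THF, rt
Reagents that add atoms: none
Why: Negishi cross-coupling: zerovalent palladium carrying CPhos, formed when the zinc reagent reduces Pd(OAc)2, inserts into a C–Br bond, the prenyl group passes from zinc to palladium, and reductive elimination forms the aryl–CH2 bond, after which the same cycle runs at the second C–Br bond. The closest known reaction type is the linear-selective palladium/dialkylbiarylphosphine coupling of 3,3-disubstituted allylzinc halides with ortho-substituted aryl bromides, used here twice on one ring. No ring is closed and no stereocentre is created. The selectivity needed is bonding through the CH2 terminus and not the CMe2 terminus of the allyl unit: the bulky, electron-rich CPhos ligand is expected to hold the allyl group as the less hindered primary σ-complex and to make reductive elimination from it faster than σ–π–σ equilibration to the tertiary isomer. The substrate secures the rest: each C–Br carbon has only one ortho substituent (the MOM-oxy group), the masked phenol offers no acidic proton and cannot cyclise onto the new alkenes, the methyl ester should be inert to the allylzinc at room temperature, and the excess of 5 is there to carry the second coupling to completion.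

**Step 5**
Reactants: 6 methyl 3-[4-(methoxymethoxy)-3,5-bis(3-methylbut-2-en-1-yl)phenyl]propanoate
Product: 7 N-methoxy-N-methyl-3-[4-(methoxymethoxy)-3,5-bis(3-methylbut-2-en-1-yl)phenyl]propanamide
Conditions: MeNH(OMe)·HCl, i-PrMgCl, THF, −20 °C to 0 °C
Reagents that add atoms: N,O-dimethylhydroxylamine hydrochloride, CNOC.Cl
Why: The chloromagnesium amide formed in the flask from the amine salt and i-PrMgCl attacks the methyl ester directly (Weinreb amide formation by ester aminolysis), and neither the MOM ether nor the prenyl groups react with a Grignard base at this temperature.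

**Step 6**
Reactants: 8 phloroglucinol (benzene-1,3,5-triol)
Product: 9 1,3,5-tris(methoxymethoxy)benzene
Conditions: MOMCl (3.6 equiv), i-Pr2NEt (4 equiv), CH2Cl2/DMF, 0 °C to rt
Reagents that add atoms: chloromethyl methyl ether, COCCl
Why: Threefold O-alkylation with the hard α-chloro ether electrophile (MOM protection) should favour oxygen over ring carbon and gives the acetal groups that later direct the lithiation.

**Step 7**
Reactants: 9 1,3,5-tris(methoxymethoxy)benzene (1.5 equiv); 7 N-methoxy-N-methyl-3-[4-(methoxymethoxy)-3,5-bis(3-methylbut-2-en-1-yl)phenyl]propanamide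
Product: 12 3-[4-(methoxymethoxy)-3,5-bis(3-methylbut-2-en-1-yl)phenyl]-1-[2,4,6-tris(methoxymethoxy)phenyl]propan-1-one, via 2,4,6-tris(methoxymethoxy)phenyllithium 10 (not isolated), via lithium hemiaminal N,O-chelate 11 (not isolated)
Conditions: 9, n-BuLi (1.4 equiv), THF, 0 °C; then 7, −78 °C to 0 °C; aq NH4Cl
Reagents that add atoms: none
Why: Directed ortho-lithiation of 9 at the carbon between two MOM-oxy groups gives aryllithium 10, which should add only once to amide 7 because the five-membered lithium chelate 11 persists until the aqueous quench and only then collapses to the ketone (Weinreb ketone synthesis).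

**Step 8**
Reactants: 12 3-[4-(methoxymethoxy)-3,5-bis(3-methylbut-2-en-1-yl)phenyl]-1-[2,4,6-tris(methoxymethoxy)phenyl]propan-1-one
Product: 13 4,2',4',6'-tetrahydroxy-3,5-diprenyldihydrochalcone, i.e. 3-[4-hydroxy-3,5-bis(3-methylbut-2-en-1-yl)phenyl]-1-(2,4,6-trihydroxyphenyl)propan-1-one
Conditions: conc. HCl (few equiv), MeOH, rt to 40 °C
Reagents that add atoms: none
Why: Acid-catalysed acetal exchange with methanol (MOM cleavage) should free all four phenols, the two ortho to the carbonyl fastest, and dilute HCl at or just above room temperature is mild enough that the trisubstituted prenyl alkenes should not be protonated.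

**Compound list**

1 | methyl 3-(4-hydroxyphenyl)propanoate | COC(=O)CCc1ccc(O)cc1 | starting material
2 | methyl 3-(3,5-dibromo-4-hydroxyphenyl)propanoate | COC(=O)CCc1cc(Br)c(O)c(Br)c1 | intermediate
3 | methyl 3-[3,5-dibromo-4-(methoxymethoxy)phenyl]propanoate | COCOc1c(Br)cc(CCC(=O)OC)cc1Br | intermediate
4 | prenyl bromide (1-bromo-3-methylbut-2-ene) | CC(C)=CCBr | starting material
5 | prenylzinc bromide, (3-methylbut-2-en-1-yl)zinc bromide, THF solution | CC(C)=CC[Zn]Br | intermediate
6 | methyl 3-[4-(methoxymethoxy)-3,5-bis(3-methylbut-2-en-1-yl)phenyl]propanoate | COCOc1c(CC=C(C)C)cc(CCC(=O)OC)cc1CC=C(C)C | intermediate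
7 | N-methoxy-N-methyl-3-[4-(methoxymethoxy)-3,5-bis(3-methylbut-2-en-1-yl)phenyl]propanamide | COCOc1c(CC=C(C)C)cc(CCC(=O)N(C)OC)cc1CC=C(C)C | intermediate
8 | phloroglucinol (benzene-1,3,5-triol) | Oc1cc(O)cc(O)c1 | starting material
9 | 1,3,5-tris(methoxymethoxy)benzene | COCOc1cc(OCOC)cc(OCOC)c1 | intermediate
10 | 2,4,6-tris(methoxymethoxy)phenyllithium | [Li]c1c(OCOC)cc(OCOC)cc1OCOC | intermediate
11 | lithium 1-[methoxy(methyl)amino]-3-[4-(methoxymethoxy)-3,5-bis(3-methylbut-2-en-1-yl)phenyl]-1-[2,4,6-tris(methoxymethoxy)phenyl]propan-1-olate (racemic tetrahedral adduct) | CON(C)C(O[Li])(CCc1cc(CC=C(C)C)c(OCOC)c(CC=C(C)C)c1)c1c(OCOC)cc(OCOC)cc1OCOC | intermediate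
12 | 3-[4-(methoxymethoxy)-3,5-bis(3-methylbut-2-en-1-yl)phenyl]-1-[2,4,6-tris(methoxymethoxy)phenyl]propan-1-one | COCOc1cc(OCOC)c(C(=O)CCc2cc(CC=C(C)C)c(OCOC)c(CC=C(C)C)c2)c(OCOC)c1 | intermediate
13 | 4,2',4',6'-tetrahydroxy-3,5-diprenyldihydrochalcone | CC(C)=CCc1cc(CCC(=O)c2c(O)cc(O)cc2O)cc(CC=C(C)C)c1O | target

**Totals**

Total step count: 8. Longest linear sequence: 6 steps (steps 1, 2, 4, 5, 7, 8).

**Steps most likely to fail**

Step 4. The twofold coupling may stall after the first prenyl group is in place, a C–Br bond may be reduced by adventitious proton sources, or some of the allyl unit may attach through its CMe2 terminus. The fallback removes the regiochemical question. It sets out from 3, which would undergo twofold Suzuki–Miyaura allylation with allylboronic acid pinacol ester (Pd(PPh3)4, CsF, THF, reflux) to give methyl 3-[4-(methoxymethoxy)-3,5-di(prop-2-en-1-yl)phenyl]propanoate F1. Twofold olefin cross-metathesis of F1 with excess 2-methyl-2-butene (second-generation Grubbs catalyst, RuCl2(=CHPh)(PCy3)(H2IMes), CH2Cl2, rt) should then turn each allyl group into a prenyl group, and the route is rejoined at 6.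

Step 7. The hindered, basic aryllithium may deprotonate the amide at its α-CH2 group or cause base-induced loss of the N-methoxy group instead of adding to the carbonyl. The fallback sets out from 7, which would be reduced with DIBAL-H (THF, −78 °C) to 3-[4-(methoxymethoxy)-3,5-bis(3-methylbut-2-en-1-yl)phenyl]propanal F2. Addition of aryllithium 10 (made from 9 as before) to this much more electrophilic aldehyde should give 3-[4-(methoxymethoxy)-3,5-bis(3-methylbut-2-en-1-yl)phenyl]-1-[2,4,6-tris(methoxymethoxy)phenyl]propan-1-ol F3. Oxidation of F3 with Dess–Martin periodinane (CH2Cl2, NaHCO3, rt) comes back to the route at 12.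

Step 8. While the hindered MOM ether on ring B is still being cleaved, the freed ring B phenol may add under acid catalysis to a neighbouring prenyl alkene to close a 2,2-dimethylchroman, or HCl or methanol may add to the alkenes. The fallback avoids protic acid. It sets out from 12, which would be treated with TMSOTf and 2,2'-bipyridyl (MeCN, 0 °C) to exchange each aryl MOM ether for a silyl ether, giving 3-[3,5-bis(3-methylbut-2-en-1-yl)-4-(trimethylsilyloxy)phenyl]-1-[2,4,6-tris(trimethylsilyloxy)phenyl]propan-1-one F4. Hydrolysis of F4 with water at neutral pH (or KF in MeOH) should release the four phenols and arrive at 13.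

**Further compounds**

F1 | step 4 | methyl 3-[4-(methoxymethoxy)-3,5-di(prop-2-en-1-yl)phenyl]propanoate | COCOc1c(CC=C)cc(CCC(=O)OC)cc1CC=C
F2 | step 7 | 3-[4-(methoxymethoxy)-3,5-bis(3-methylbut-2-en-1-yl)phenyl]propanal | COCOc1c(CC=C(C)C)cc(CCC=O)cc1CC=C(C)C
F3 | step 7 | 3-[4-(methoxymethoxy)-3,5-bis(3-methylbut-2-en-1-yl)phenyl]-1-[2,4,6-tris(methoxymethoxy)phenyl]propan-1-ol (racemic) | COCOc1cc(OCOC)c(C(O)CCc2cc(CC=C(C)C)c(OCOC)c(CC=C(C)C)c2)c(OCOC)c1
F4 | step 8 | 3-[3,5-bis(3-methylbut-2-en-1-yl)-4-(trimethylsilyloxy)phenyl]-1-[2,4,6-tris(trimethylsilyloxy)phenyl]propan-1-one | C[Si](C)(C)Oc1cc(O[Si](C)(C)C)c(C(=O)CCc2cc(CC=C(C)C)c(O[Si](C)(C)C)c(CC=C(C)C)c2)c(O[Si](C)(C)C)c1
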